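**Assumptions (one line each)**
- (E)-Geranylacetone is bought as the single E isomer (≥97% E).
- In Step 18 the quinidine-derived catalyst is assumed to deliver the epoxide face shown; if the sense is opposite, the quinine-derived pseudoenantiomer is used instead.

**Conventions.** Drimane numbering for the decalin: C1–C10 ring carbons, C11 = CH2 on C9, C12 = CH3 on C8, angular CH3 on C10, and 4α-CH2O / 4β-CH3 on C4. Ar = 5-methoxy-4-{[(tert-butyldimethylsilyl)oxy]methyl}-2-[(triisopropylsilyl)oxy]phenyl. Target descriptors in this numbering: 4R,5R,9S,10R; epoxycyclohexenone 1′S (quaternary epoxide C), 2′S (epoxide CH), 6′R (carbinol), with the OH anti to the epoxide O.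

## Retrosynthetic overview

1. Epoxyquinol, made last: target ⇐ ketal alcohol 21 ⇐ epoxy ketone 20 ⇐ p-quinone monoketal 19 ⇐ p-methoxyphenol 18 (dearomatisation; new catalyst-controlled nucleophilic epoxidation; anti-selective reduction; HF).
2. Δ7-8-methyl unit: 17 ⇐ C8 ketone 15 via kinetic enol triflate and methyl cross-coupling; the C3-OH left by the cyclisation is removed by Barton–McCombie.
3. Rings A and B together: decalone 13 ⇐ acyclic epoxy silyl enol ether 12 by one epoxide-initiated cationic bicyclisation (sets C4, C5, C10, C9).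
4. 12 ⇐ enone 11 ⇐ aldol union of epoxy ketone 4 (geranylacetone; SeO2, Sharpless epoxidation) with aryl aldehyde 9 (from 4-bromo-2,5-dimethoxybenzaldehyde).
5. Ring order: arene (purchased) → A/B decalin in one step → arene dearomatised → epoxide ring.

## Route

**Step 1**
Reactants: 1, (E)-geranylacetone
Product: 2, (5E,9E)-11-hydroxy-6,10-dimethylundeca-5,9-dien-2-one
Conditions: SeO2 (0.3 equiv), t-BuOOH (3 equiv), salicylic acid (cat.), CH2Cl2, rt
Reagents that add atoms: selenium dioxide, O=[Se]=O (O source); tert-butyl hydroperoxide, CC(C)(C)OO (reoxidant)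
Why: Catalytic SeO2 allylic oxidation (ene/[2,3]) is selective for the (E)-methyl of the terminal trisubstituted alkene and gives the (E)-allylic alcohol needed for directed epoxidation; no stereocentre is formed.

**Step 2**
Reactants: 2
Product: 3, (5E)-8-[(2S,3S)-3-(hydroxymethyl)-3-methyloxiran-2-yl]-6-methyloct-5-en-2-one
Conditions: Ti(OiPr)4 (10 mol %), L-(+)-DET (12 mol %), t-BuOOH, 4 Å MS, CH2Cl2, −20 °C
Reagents that add atoms: tert-butyl hydroperoxide, CC(C)(C)OO
Why: Katsuki–Sharpless asymmetric epoxidation touches only the allylic-alcohol alkene; L-(+)-tartrate gives the (2S,3S)-epoxide (same facial sense as geraniol → (2S,3S)-epoxygeraniol), which fixes the absolute configuration of the decalin.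

**Step 3**
Reactants: 3
Product: 4, TBS ether of 3
Conditions: TBSCl, imidazole, DMF, 0 °C → rt
Reagents that add atoms: tert-butyldimethylsilyl chloride, C[Si](C)(Cl)C(C)(C)C
Why: Standard silylation of the primary alcohol; a bulky, weakly Lewis-basic silyl ether is the least participating group next to the epoxide for the later cyclisation.

**Step 4**
Reactants: 5, 4-bromo-2,5-dimethoxybenzaldehyde
Product: 6, 4-bromo-2-hydroxy-5-methoxybenzaldehyde
Conditions: BCl3 (1.2 equiv), CH2Cl2, −78 → 0 °C
Reagents that add atoms: none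
Why: Chelation-controlled Lewis-acid demethylation cleaves only the methyl ether ortho to the formyl group, differentiating the two oxygens.

**Step 5**
Reactants: 6
Product: 7, 4-bromo-5-methoxy-2-[(triisopropylsilyl)oxy]benzaldehyde
Conditions: TIPSOTf, 2,6-lutidine, CH2Cl2, 0 °C
Reagents that add atoms: triisopropylsilyl triflate, CC(C)[Si](OS(=O)(=O)C(F)(F)F)(C(C)C)C(C)C
Why: Silylation of the phenol; aryl OTIPS is robust to base and Lewis acid yet can later be removed selectively in the presence of alkyl TBS ethers.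

**Step 6**
Reactants: 7
Product: 8, 4-(hydroxymethyl)-5-methoxy-2-[(triisopropylsilyl)oxy]benzaldehyde
Conditions: Bu3SnCH2OH (1.3 equiv), Pd(PPh3)4 (5 mol %), 1,4-dioxane, 90 °C
Reagents that add atoms: tributyl(hydroxymethyl)stannane, CCCC[Sn](CCCC)(CCCC)CO
Why: Migita–Kosugi–Stille hydroxymethylation of the aryl bromide (activated by the para-formyl group) under neutral conditions that spare the aldehyde and aryl silyl ether.

**Step 7**
Reactants: 8
Product: 9, 4-{[(tert-butyldimethylsilyl)oxy]methyl}-5-methoxy-2-[(triisopropylsilyl)oxy]benzaldehyde (Ar–CHO)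
Conditions: TBSCl, imidazole, CH2Cl2, rt
Reagents that add atoms: tert-butyldimethylsilyl chloride, C[Si](C)(Cl)C(C)(C)C
Why: Standard silylation of the benzylic alcohol.

**Step 8**
Reactants: 4; 9
Product: 10, (6E)-1-Ar-1-hydroxy-7-methyl-9-[(2S,3S)-3-(TBSO-methyl)-3-methyloxiran-2-yl]non-6-en-3-one (both C1 epimers)
Conditions: LDA (1.05 equiv), THF, −78 °C; add 9, −78 °C; AcOH quench at −78 °C
Reagents that add atoms: none
Why: Directed crossed aldol: the kinetic lithium enolate forms at the methyl group of the methyl ketone and adds to the non-enolisable aldehyde, making the C9–C11 bond; the cold quench prevents retro-aldol and O→O silyl migration, and the new carbinol centre is erased in Step 9.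

**Step 9**
Reactants: 10
Product: 11, (1E,6E)-1-Ar-7-methyl-9-[(2S,3S)-3-(TBSO-methyl)-3-methyloxiran-2-yl]nona-1,6-dien-3-one
Conditions: MsCl, Et3N, CH2Cl2, 0 °C; then DBU, rt
Reagents that add atoms: none
Why: Mesylation and E1cB elimination of the β-hydroxy ketone give the conjugated (E)-enone.

**Step 10**
Reactants: 11
Product: 12, (2Z,6E)-triethylsilyl enol ether, Ar–CH2–CH=C(OSiEt3)–CH2CH2–CH=C(CH3)–CH2CH2–[(2S,3S)-epoxide]
Conditions: Et3SiH (1.5 equiv), RhCl(PPh3)3 (2 mol %), THF, 50 °C
Reagents that add atoms: triethylsilane, CC[SiH](CC)CC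
Why: Rh-catalysed 1,4-hydrosilylation of the s-cis enone puts H on C11 and Si on O, giving the regiodefined (Z)-silyl enol ether toward C9; this geometry (C7 trans to C11) is the one that translates into an equatorial C9 substituent.

**Step 11**
Reactants: 12
Product: 13, 11-Ar-3β-hydroxy-4α-(TBSO-methyl)-12-nordriman-8-one (5α-H, 10β-CH3, 4β-CH3, 9β-CH2Ar)
Conditions: MeAlCl2 (3 equiv), CH2Cl2, −94 → −78 °C; Et3N/MeOH then aq. Rochelle salt; PPTS/MeOH at 0 °C if any O-silylated product remains
Reagents that add atoms: none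
Why: Epoxide-initiated, silyl-enol-ether-terminated cationic polyene bicyclisation through a chair–chair (Stork–Eschenmoser) transition state with anti opening at the tertiary epoxide carbon; the epoxide sets 3β-OH, the E-allylic geometry puts CH2OTBS equatorial (4α), the 6E alkene gives the trans ring fusion (5α-H, 10β-CH3) and the Z enol ether gives 9β-CH2Ar.

**Step 12**
Reactants: 13
Product: 14, 3β-O-(imidazol-1-ylthiocarbonyl) derivative of 13
Conditions: 1,1′-thiocarbonyldiimidazole (3 equiv), DMAP (0.3 equiv), 1,2-dichloroethane, 80 °C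
Reagents that add atoms: 1,1′-thiocarbonyldiimidazole, S=C(n1ccnc1)n1ccnc1
Why: Thioacylation of the hindered secondary alcohol under near-neutral conditions that tolerate the ketone and silyl ethers; first half of a Barton–McCombie deoxygenation.

**Step 13**
Reactants: 14
Product: 15, 11-Ar-4α-(TBSO-methyl)-12-nordriman-8-one
Conditions: n-Bu3SnH (2 equiv), AIBN (0.2 equiv), toluene, 100 °C
Reagents that add atoms: none
Why: Barton–McCombie radical deoxygenation removes the C3 oxygen that served only as the initiating epoxide; no stereocentre is affected.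

**Step 14**
Reactants: 15
Product: 16, 11-Ar-4α-(TBSO-methyl)-12-nordrim-7-en-8-yl trifluoromethanesulfonate
Conditions: KHMDS (1.2 equiv), THF, −78 °C; PhNTf2 (1.3 equiv), −78 → 0 °C
Reagents that add atoms: N-phenyl-bis(trifluoromethanesulfonimide), O=S(=O)(N(c1ccccc1)S(=O)(=O)C(F)(F)F)C(F)(F)F
Why: Kinetic deprotonation occurs at the C7 methylene (C9–H is tertiary and flanked by quaternary C10), so O-triflation fixes the alkene at C7=C8 and leaves C9 untouched.

**Step 15**
Reactants: 16
Product: 17, 11-Ar-4α-(TBSO-methyl)drim-7-ene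
Conditions: Fe(acac)3 (10 mol %), MeMgBr (2 equiv), THF/NMP, −30 → 0 °C
Reagents that add atoms: methylmagnesium bromide, C[Mg]Br
Why: Iron-catalysed Kumada-type cross-coupling of the alkenyl triflate installs the C8 methyl without moving the double bond.

**Step 16**
Reactants: 17
Product: 18, phenol: 2-{[4α-(TBSO-methyl)drim-7-en-11-yl]}-4-methoxy-5-(TBSO-methyl)phenol
Conditions: TBAF (1.0 equiv), THF, −40 → −20 °C
Reagents that add atoms: none
Why: Aryl silyl ethers are cleaved by fluoride far faster than primary alkyl TBS ethers because phenoxide is the better leaving group, so only the phenol is unmasked.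

**Step 17**
Reactants: 18
Product: 19, 2-{[4α-(TBSO-methyl)drim-7-en-11-yl]}-4,4-dimethoxy-5-(TBSO-methyl)cyclohexa-2,5-dien-1-one
Conditions: PhI(OAc)2 (1.1 equiv), NaHCO3, MeOH, 0 °C
Reagents that add atoms: methanol, CO
Why: Hypervalent-iodine oxidative dearomatisation of a p-methoxyphenol gives the p-quinone monoketal regiospecifically: the phenol carbon (next to the drimanylmethyl carbon) becomes C=O and the OMe carbon becomes the ketal.

**Step 18**
Reactants: 19
Product: 20, 2,3-epoxide of 19 (epoxide O on the face shown in the SMILES; the quaternary epoxide carbon bears the drimanylmethyl group)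
Conditions: t-BuOOH (2 equiv), powdered KOH (1.5 equiv), toluene, −20 °C, 10 mol % N-[3,5-bis(trifluoromethyl)benzyl]-9-deoxy-9-epi-9-[3-(3,5-bis(trifluoromethyl)phenyl)ureido]quinidinium bromide
Reagents that add atoms: tert-butyl hydroperoxide, CC(C)(C)OO
Why: Proposed new method: catalyst-controlled diastereoselective Weitz–Scheffer epoxidation of an α-alkyl p-quinone monoketal under bifunctional chiral phase-transfer catalysis — the ammonium ion-pairs t-BuOO⁻ while the urea N–H's hydrogen-bond the C1 carbonyl, so peroxide adds only to the unsubstituted, ketal-flanked β-carbon C3 (not the CH2OTBS-bearing C5) from the face left open by the quinoline wall, and the ammonium-bound dienolate closes by 3-exo attack of C2 on the O–O bond (loss of t-BuO⁻) to form the quaternary epoxide carbon; the nearest drimane stereocentre (C9) is insulated by the CH2 spacer, so the catalyst should dictate both epoxide stereocentres; closest known reaction type is cinchona-ammonium phase-transfer epoxidation of 2-alkyl-1,4-naphthoquinones and of 2-acylamino quinone monoketals, not shown for α-alkyl benzoquinone monoketals or for catalyst-controlled diastereoselection on a chiral substrate.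

**Step 19**
Reactants: 20
Product: 21, trans-epoxy alcohol (C1 carbinol; OH anti to the epoxide O, syn to the drimanylmethyl group)
Conditions: NaBH4, CeCl3·7H2O, MeOH, −78 °C
Reagents that add atoms: none
Why: Luche reduction of the α,β-epoxy ketone: hydride is expected to enter on the epoxide-oxygen face (Ce-bridged) and anti to the CH2R group on the adjacent quaternary carbon, giving the trans-epoxy alcohol.

**Step 20**
Reactants: 21
Product: 22, epoxypholamin A
Conditions: 48% aq. HF, MeCN, 0 °C → rt
Reagents that add atoms: water, O (carbonyl oxygen from ketal hydrolysis)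
Why: One mildly acidic operation removes both primary TBS ethers and hydrolyses the dimethyl ketal to the enone; the stereocentres are not epimerisable under these conditions.

## Compound list

1 | (E)-geranylacetone, (5E)-6,10-dimethylundeca-5,9-dien-2-one | CC(=O)CC/C=C(\C)CCC=C(C)C | starting material
2 | (5E,9E)-11-hydroxy-6,10-dimethylundeca-5,9-dien-2-one | CC(=O)CC/C=C(\C)CC/C=C(\C)CO | intermediate
3 | (5E)-8-[(2S,3S)-3-(hydroxymethyl)-3-methyloxiran-2-yl]-6-methyloct-5-en-2-one | CC(=O)CC/C=C(\C)CC[C@@H]1O[C@@]1(C)CO | intermediate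
4 | TBS ether of 3 | CC(=O)CC/C=C(\C)CC[C@@H]1O[C@@]1(C)CO[Si](C)(C)C(C)(C)C | intermediate
5 | 4-bromo-2,5-dimethoxybenzaldehyde | COc1cc(C=O)c(OC)cc1Br | starting material
6 | 4-bromo-2-hydroxy-5-methoxybenzaldehyde | COc1cc(C=O)c(O)cc1Br | intermediate
7 | 4-bromo-5-methoxy-2-(triisopropylsilyloxy)benzaldehyde | COc1cc(C=O)c(O[Si](C(C)C)(C(C)C)C(C)C)cc1Br | intermediate
8 | 4-(hydroxymethyl)-5-methoxy-2-(triisopropylsilyloxy)benzaldehyde | COc1cc(C=O)c(O[Si](C(C)C)(C(C)C)C(C)C)cc1CO | intermediate
9 | 4-(TBSO-methyl)-5-methoxy-2-(triisopropylsilyloxy)benzaldehyde | COc1cc(C=O)c(O[Si](C(C)C)(C(C)C)C(C)C)cc1CO[Si](C)(C)C(C)(C)C | intermediate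
10 | aldol adduct, β-hydroxy ketone (C1 epimers) | O=C(CC(O)c1cc(OC)c(CO[Si](C)(C)C(C)(C)C)cc1O[Si](C(C)C)(C(C)C)C(C)C)CC/C=C(\C)CC[C@@H]1O[C@@]1(C)CO[Si](C)(C)C(C)(C)C | intermediate
11 | (1E,6E)-aryl enone epoxide | O=C(/C=C/c1cc(OC)c(CO[Si](C)(C)C(C)(C)C)cc1O[Si](C(C)C)(C(C)C)C(C)C)CC/C=C(\C)CC[C@@H]1O[C@@]1(C)CO[Si](C)(C)C(C)(C)C | intermediate
12 | (2Z,6E)-triethylsilyl enol ether epoxide | CC[Si](CC)(CC)O/C(=C\Cc1cc(OC)c(CO[Si](C)(C)C(C)(C)C)cc1O[Si](C(C)C)(C(C)C)C(C)C)CC/C=C(\C)CC[C@@H]1O[C@@]1(C)CO[Si](C)(C)C(C)(C)C | intermediate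
13 | 11-Ar-3β-hydroxy-4α-(TBSO-methyl)-12-nordriman-8-one | O=C1CC[C@H]2[C@](C)(CO[Si](C)(C)C(C)(C)C)[C@@H](O)CC[C@]2(C)[C@H]1Cc1cc(OC)c(CO[Si](C)(C)C(C)(C)C)cc1O[Si](C(C)C)(C(C)C)C(C)C | intermediate
14 | 3β-O-(imidazol-1-ylthiocarbonyl) derivative of 13 | O=C1CC[C@H]2[C@](C)(CO[Si](C)(C)C(C)(C)C)[C@@H](OC(=S)n3ccnc3)CC[C@]2(C)[C@H]1Cc1cc(OC)c(CO[Si](C)(C)C(C)(C)C)cc1O[Si](C(C)C)(C(C)C)C(C)C | intermediate
15 | 11-Ar-4α-(TBSO-methyl)-12-nordriman-8-one | O=C1CC[C@H]2[C@](C)(CO[Si](C)(C)C(C)(C)C)CCC[C@]2(C)[C@H]1Cc1cc(OC)c(CO[Si](C)(C)C(C)(C)C)cc1O[Si](C(C)C)(C(C)C)C(C)C | intermediate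
16 | Δ7 enol triflate of 15 | O=S(=O)(OC1=CC[C@H]2[C@](C)(CO[Si](C)(C)C(C)(C)C)CCC[C@]2(C)[C@H]1Cc1cc(OC)c(CO[Si](C)(C)C(C)(C)C)cc1O[Si](C(C)C)(C(C)C)C(C)C)C(F)(F)F | intermediate
17 | 11-Ar-4α-(TBSO-methyl)drim-7-ene | CC1=CC[C@H]2[C@](C)(CO[Si](C)(C)C(C)(C)C)CCC[C@]2(C)[C@H]1Cc1cc(OC)c(CO[Si](C)(C)C(C)(C)C)cc1O[Si](C(C)C)(C(C)C)C(C)C | intermediate
18 | free phenol of 17 | CC1=CC[C@H]2[C@](C)(CO[Si](C)(C)C(C)(C)C)CCC[C@]2(C)[C@H]1Cc1cc(OC)c(CO[Si](C)(C)C(C)(C)C)cc1O | intermediate
19 | p-quinone monoketal (4,4-dimethoxycyclohexa-2,5-dienone) | CC1=CC[C@H]2[C@](C)(CO[Si](C)(C)C(C)(C)C)CCC[C@]2(C)[C@H]1CC1=CC(OC)(OC)C(CO[Si](C)(C)C(C)(C)C)=CC1=O | intermediate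
20 | epoxy ketone monoketal | CC1=CC[C@H]2[C@](C)(CO[Si](C)(C)C(C)(C)C)CCC[C@]2(C)[C@H]1C[C@@]12O[C@@H]1C(OC)(OC)C(CO[Si](C)(C)C(C)(C)C)=CC2=O | intermediate
21 | trans-epoxy alcohol monoketal | CC1=CC[C@H]2[C@](C)(CO[Si](C)(C)C(C)(C)C)CCC[C@]2(C)[C@H]1C[C@@]12O[C@@H]1C(OC)(OC)C(CO[Si](C)(C)C(C)(C)C)=C[C@H]2O | intermediate
22 | epoxypholamin A | CC1=CC[C@H]2[C@](C)(CO)CCC[C@]2(C)[C@H]1C[C@@]12O[C@@H]1C(=O)C(CO)=C[C@H]2O | target

## Summary

**Total step count:** 20 (3 to make 4, 4 to make 9, 13 after their union).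

**Longest linear sequence:** 17 steps (5 → 9 → 22); 16 steps from geranylacetone.

**Three steps most likely to fail, with fallbacks**

1. **Step 18 (proposed new catalyst-controlled epoxidation).** Risks are low facial selectivity or a mismatched catalyst/substrate pairing. Fallback (known chemistry): run a plain Weitz–Scheffer epoxidation (t-BuOOH/DBU or H2O2/LiOH) and separate the two epoxide products by chromatography; they are diastereomers, not enantiomers, because the drimane is enantiopure. If selectivity is still wanted, free the benzylic alcohol and use the stoichiometric tartrate-mediated, hydroxyl-directed epoxidation (Ph3COOH, NaHMDS, DIPT).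

2. **Step 11 (cationic bicyclisation of the silyloxymethyl epoxide).** Risks are a 1,2-hydride shift from the CH2OTBS carbon (epoxide → β-silyloxy aldehyde) or incomplete cyclisation. Fallback: cyclise the gem-dimethyl (S)-epoxide analogue, which is the best-precedented substrate type. Then oxidise C3-OH to the ketone, form the O-methyl oxime, and introduce the 4α-CH2O group by oxime-directed Pd(OAc)2/PhI(OAc)2 acetoxylation of the equatorial C4 methyl, before removing the C3 oxygen.

3. **Step 19 (facial selectivity of the epoxy-ketone reduction).** The risk is that the cis-epoxy alcohol predominates. Fallback: take the cis alcohol and invert the carbinol by Mitsunobu reaction (4-nitrobenzoic acid, DIAD, PPh3), then mild methanolysis, before the final HF step.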